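**Plan**

- Numbering as in prostanoids: C1 is the ester carbon, C5=C6 and C7=C8 the diene, ring C8–C12 (C9 ketone, C10 chlorinated, C12 acetoxylated), C13–C20 the octenyl chain.
- Enabling feature: C12 is a tertiary carbinol bonded to ring carbon C11 and to C8, a carbon that can be a ketone. This is an α-ketol, so C11–C12 is cut by a reverse acyloin shift to an achiral 1-acylcyclobutanol (C8 carbinol, C12 acyl carbon).
- Cuts in retrosynthetic order: acetyl–O at C12, C10–Cl (through the 10,11-epoxide), C10=C11, C4–C5, C5=C6, then C6–C7/C7=C8 together with a temporary O12–C6 lactone tether, C9–O, C11–C12 (key step), C8–C12 and C12–C13 (dithiane).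
- Forward: octenyl bromide, dithiane and cyclobutanone give the acylcyclobutanol; ring expansion forms the only carbocycle; C9 is oxygenated; a butenolide ring is closed from the C12 hydroxyl onto the C8 ketone and then opened to extend the C1–C6 chain; finally the ring is oxidised, chlorinated and acetylated.
- Stereochemistry: C12 from the chiral aluminium catalyst in the ring expansion; 14Z from (Z)-oct-2-en-1-ol; 7E is enforced by the lactone tether, which holds C6 cis to C12; 5E from the chromium iodo-olefination and a stereoretentive coupling.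

Key step: step 5

Remark: which enantiomer of the N,N′-dioxide ligand delivers the (S)-ketol cannot be assigned in advance; it is chosen by a test reaction.

**Route**

Step 1
Reactants: 1 (2Z)-oct-2-en-1-ol
Product: 2 (2Z)-1-bromooct-2-ene
Conditions: CBr4, PPh3, CH2Cl2, 0 °C
Reagents that add atoms: carbon tetrabromide, BrC(Br)(Br)Br
Why: Appel bromination displaces the alkoxyphosphonium group by SN2 at the primary carbon, so at 0 °C the Z alkene should survive without allylic transposition.

Step 2
Reactants: 3 1,3-dithiane; 2 (2Z)-1-bromooct-2-ene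
Product: 4 2-[(2Z)-oct-2-en-1-yl]-1,3-dithiane
Conditions: n-BuLi, THF, −30 °C; then 2, −78 → 0 °C
Reagents that add atoms: none
Why: Corey–Seebach alkylation, in which the soft 2-lithiodithiane should displace the primary allylic bromide directly (SN2, not SN2′) and give the linear Z-octenyl dithiane carrying the masked C12 acyl carbon.

Step 3
Reactants: 4 2-[(2Z)-oct-2-en-1-yl]-1,3-dithiane; 5 cyclobutanone
Product: 6 1-{2-[(2Z)-oct-2-en-1-yl]-1,3-dithian-2-yl}cyclobutan-1-ol
Conditions: n-BuLi, THF, −25 °C; then 5, −78 °C; H2O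
Reagents that add atoms: none
Why: a second lithiation at the dithiane carbon gives an acyl-anion equivalent that should add cleanly to the strained, electrophilic cyclobutanone (Corey–Seebach 1,2-addition), forming the C8–C12 bond.

Step 4
Reactants: 6 1-{2-[(2Z)-oct-2-en-1-yl]-1,3-dithian-2-yl}cyclobutan-1-ol
Product: 7 1-[(3Z)-non-3-enoyl]cyclobutan-1-ol
Conditions: MeI, CaCO3, MeCN–H2O (4:1), 40 °C
Reagents that add atoms: water, O
Why: alkylative dithioacetal hydrolysis (S-methylation, then capture of the thionium ion by water) under buffered, near-neutral conditions should unmask the ketone without moving the β,γ-Z alkene into conjugation and without a strong Lewis acid that could start an uncontrolled ring expansion.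

Step 5
Reactants: 7 1-[(3Z)-non-3-enoyl]cyclobutan-1-ol
Product: 8 (2S)-2-hydroxy-2-[(2Z)-oct-2-en-1-yl]cyclopentan-1-one
Conditions: Al(OTf)3 (10 mol %), N,N′-dioxide ligand from pipecolic acid with 2,6-diisopropylanilide arms (11 mol %, the enantiomer that delivers the (S)-ketol), 4 Å molecular sieves, ClCH2CH2Cl, 35 °C
Reagents that add atoms: none
Why: Two-point binding of the tertiary hydroxyl and the acyl oxygen of 7 to the chiral N,N′-dioxide complex of trivalent aluminium polarises the ketone, and a ring C–C bond then shifts suprafacially from C8 to C12 while the carbinol becomes the C8 ketone, which is the α-ketol (acyloin) rearrangement. The closest known reactions are the Lewis-acid ring expansions of 1-acylcyclobutanols to 2-hydroxycyclopentanones and their catalytic enantioselective variants with chiral Lewis acids. The five-membered ring C8–C12 is not closed by attack of a tethered nucleophile but by one-carbon ring expansion, the C11–C12 bond forming as the C8–C11 bond breaks, and the release of cyclobutane strain should make the shift practically irreversible. The only new stereocentre, C12, is created from the flat acyl carbon, and the ligand decides which of the two enantiotopic ring methylenes moves to which carbonyl face, so that the (S)-ketol (R at C12 of the target) is expected. The step needs discrimination between enantiotopic carbons, which is possible because 7 is achiral with a mirror plane through C8 and C10, so that the catalyst alone differentiates them. It also has to outrun conjugation of the skipped Z alkene and a second, degenerate shift of the octenyl group in 8, both of which the mild, non-basic conditions and the lack of strain in the product should suppress.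

Step 6
Reactants: 8 (2S)-2-hydroxy-2-[(2Z)-oct-2-en-1-yl]cyclopentan-1-one
Product: 9 (2S)-2,5-dihydroxy-2-[(2Z)-oct-2-en-1-yl]cyclopentan-1-one (C5 epimers)
Conditions: KN(SiMe3)2 (2.2 equiv), THF, −78 °C; 2-(phenylsulfonyl)-3-phenyloxaziridine, −78 °C; AcOH
Reagents that add atoms: 2-(phenylsulfonyl)-3-phenyloxaziridine, O=S(=O)(N1OC1c1ccccc1)c1ccccc1
Why: enolate hydroxylation with the N-sulfonyloxaziridine (Davis oxidation) should oxygenate C9 alone, because C12 is quaternary and C9 is the only enolisable position of the alkoxide–enolate dianion, and the epimer mixture at the new carbinol is harmless since C9 later becomes the ketone.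

Step 7
Reactants: 9 (2S)-2,5-dihydroxy-2-[(2Z)-oct-2-en-1-yl]cyclopentan-1-one
Product: 10 (3S)-3-hydroxy-3-[(2Z)-oct-2-en-1-yl]-2-oxocyclopentyl acetate (C1 epimers)
Conditions: Ac2O (1.1 equiv), pyridine, CH2Cl2, 0 °C
Reagents that add atoms: acetic anhydride, CC(=O)OC(C)=O
Why: chemoselective O-acylation, in which the secondary C9 hydroxyl should react without DMAP while the hindered tertiary C12 hydroxyl stays free to carry the tether.

Step 8
Reactants: 10 (3S)-3-hydroxy-3-[(2Z)-oct-2-en-1-yl]-2-oxocyclopentyl acetate; 11 (triphenylphosphoranylidene)ketene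
Product: 13 (6aS)-6a-[(2Z)-oct-2-en-1-yl]-2-oxo-4,5,6,6a-tetrahydro-2H-cyclopenta[b]furan-4-yl acetate, via acyl ylide 12 (not isolated)
Conditions: toluene, 110 °C
Reagents that add atoms: none
Why: the ketenylidene ylide (Bestmann ylide) acylates the tertiary hydroxyl to a stabilised ester ylide that closes on the C8 ketone by intramolecular Wittig reaction, so that C6 and C7 are added and the new C7=C8 bond lies in a five-membered lactone, where C6 is necessarily cis to C12, the geometry that becomes 7E.

Step 9
Reactants: 13 (6aS)-6a-[(2Z)-oct-2-en-1-yl]-2-oxo-4,5,6,6a-tetrahydro-2H-cyclopenta[b]furan-4-yl acetate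
Product: 14 (6aS)-6a-[(2Z)-oct-2-en-1-yl]-4,5,6,6a-tetrahydro-2H-cyclopenta[b]furan-2,4-diol (epimers at C2 and C4)
Conditions: i-Bu2AlH (3.2 equiv), CH2Cl2, −78 °C; MeOH, aq. potassium sodium tartrate (KNaC4H4O6)
Reagents that add atoms: none
Why: half-reduction of the butenolide to the lactol should stop at the tetrahedral aluminate at −78 °C, the same hydride cleaves the C9 acetate, and the quaternary C12 rules out aromatisation of the lactol to a furan.

Step 10
Reactants: 14 (6aS)-6a-[(2Z)-oct-2-en-1-yl]-4,5,6,6a-tetrahydro-2H-cyclopenta[b]furan-2,4-diol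
Product: 15 (1S,2Z)-2-[(2E)-3-iodoprop-2-en-1-ylidene]-1-[(2Z)-oct-2-en-1-yl]cyclopentane-1,3-diol (C3 epimers)
Conditions: CrCl2 (8 equiv), CHI3 (3 equiv), THF–dioxane, 0 → 25 °C
Reagents that add atoms: iodoform, IC(I)I
Why: Takai iodo-olefination, in which the hydroxy enal in equilibrium with the lactol is trapped by the gem-dichromium species formed from iodoform and divalent chromium, and anti elimination from the adduct should give the E alkenyl iodide (C5=C6) under non-basic conditions that leave the tether-derived C7=C8 geometry untouched.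

Step 11
Reactants: 15 (1S,2Z)-2-[(2E)-3-iodoprop-2-en-1-ylidene]-1-[(2Z)-oct-2-en-1-yl]cyclopentane-1,3-diol; 16 methyl but-3-enoate
Product: 18 methyl (5E,7Z,12S,14Z)-9,12-dihydroxyprosta-5,7,14-trien-1-oate (C9 epimers), via alkylborane 17 (not isolated)
Conditions: 16, 9-BBN-H (0.95 equiv relative to 16), THF, 0 → 25 °C; then 15, Pd(dppf)Cl2 (5 mol %), AsPh3, Cs2CO3, DMF–H2O, 25 °C
Reagents that add atoms: none
Why: anti-Markovnikov hydroboration of the terminal alkene followed by B-alkyl Suzuki–Miyaura coupling joins C4 to C5 with retention of the alkenyl iodide geometry, tolerates the ester and the free hydroxyls, and the deficit of borane leaves no B–H to attack the alkenes of 15.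

Step 12
Reactants: 18 methyl (5E,7Z,12S,14Z)-9,12-dihydroxyprosta-5,7,14-trien-1-oate
Product: 19 methyl (5E,7E,12S,14Z)-12-hydroxy-9-oxoprosta-5,7,14-trien-1-oate
Conditions: MnO2 (excess), CH2Cl2, 25 °C, dark
Reagents that add atoms: none
Why: MnO2 oxidises the allylic (dienylic) secondary alcohol selectively and leaves the tertiary alcohol and the isolated alkene alone, both C9 epimers converge on the ketone, and the 7Z label turns into 7E only because the CIP priority at C8 changes, not the geometry.

Step 13
Reactants: 19 methyl (5E,7E,12S,14Z)-12-hydroxy-9-oxoprosta-5,7,14-trien-1-oate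
Product: 22 methyl (5E,7E,12R,14Z)-12-hydroxy-9-oxoprosta-5,7,10,14-tetraen-1-oate, via bis(trimethylsilyl) dienol ether 20 (not isolated), via 12-O-trimethylsilyl enone 21 (not isolated)
Conditions: TMSOTf (2.5 equiv), Et3N, CH2Cl2, 0 °C; then Pd(OAc)2 (1.1 equiv), MeCN, 25 °C; aq. citric acid, THF
Reagents that add atoms: none
Why: Saegusa–Ito oxidation, in which enol silylation can only occur toward C10 because C8 bears no hydrogen, palladation at C10 and β-hydride elimination from C11 give the C10=C11 enone, and the tertiary silyl ether formed in passing is cleaved in the acidic work-up.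

Step 14
Reactants: 22 methyl (5E,7E,12R,14Z)-12-hydroxy-9-oxoprosta-5,7,10,14-tetraen-1-oate
Product: 23 methyl (5E,7E,12S,14Z)-10,11-epoxy-12-hydroxy-9-oxoprosta-5,7,14-trien-1-oate (epoxide diastereomers)
Conditions: t-BuOOH (in decane), DBU, CH2Cl2, 0 °C, dark
Reagents that add atoms: tert-butyl hydroperoxide, CC(C)(C)OO
Why: Weitz–Scheffer nucleophilic epoxidation, in which the hydroperoxide anion should add to C11, the β-carbon of the strained endocyclic enone and the most electrophilic site of such cross-conjugated dienones, while the electron-rich Z alkene is inert to this nucleophilic oxidant.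

Step 15
Reactants: 23 methyl (5E,7E,12S,14Z)-10,11-epoxy-12-hydroxy-9-oxoprosta-5,7,14-trien-1-oate
Product: 25 methyl (5E,7E,12R,14Z)-10-chloro-12-hydroxy-9-oxoprosta-5,7,10,14-tetraen-1-oate, via chlorohydrin 24 (not isolated)
Conditions: HCl (4 M in dioxane), CH2Cl2, 0 → 25 °C
Reagents that add atoms: hydrogen chloride, Cl
Why: the classical conversion of an α,β-epoxy ketone into an α-chloro enone, in which chloride opens the protonated epoxide at C10 (SN2 next to the carbonyl) and the resulting β-hydroxy ketone dehydrates through its enol, both epoxide diastereomers converging on the same product.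

Step 16
Reactants: 25 methyl (5E,7E,12R,14Z)-10-chloro-12-hydroxy-9-oxoprosta-5,7,10,14-tetraen-1-oate
Product: 26 methyl (5E,7E,12R,14Z)-12-acetoxy-10-chloro-9-oxoprosta-5,7,10,14-tetraen-1-oate
Conditions: Ac2O, Et3N, DMAP (cat.), CH2Cl2, 0 → 25 °C, dark
Reagents that add atoms: acetic anhydride, CC(=O)OC(C)=O
Why: DMAP-catalysed acyl transfer acetylates the tertiary allylic alcohol, the only hydroxyl left, and the mild base should not disturb the dienone geometry.

**Compound list**

1 | (2Z)-oct-2-en-1-ol | CCCCC/C=C\CO | starting material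
2 | (2Z)-1-bromooct-2-ene | CCCCC/C=C\CBr | intermediate
3 | 1,3-dithiane | C1CSCSC1 | starting material
4 | 2-[(2Z)-oct-2-en-1-yl]-1,3-dithiane | CCCCC/C=C\CC1SCCCS1 | intermediate
5 | cyclobutanone | O=C1CCC1 | starting material
6 | 1-{2-[(2Z)-oct-2-en-1-yl]-1,3-dithian-2-yl}cyclobutan-1-ol | CCCCC/C=C\CC1(SCCCS1)C1(O)CCC1 | intermediate
7 | 1-[(3Z)-non-3-enoyl]cyclobutan-1-ol | CCCCC/C=C\CC(=O)C1(O)CCC1 | intermediate
8 | (2S)-2-hydroxy-2-[(2Z)-oct-2-en-1-yl]cyclopentan-1-one | CCCCC/C=C\C[C@@]1(O)CCCC1=O | intermediate
9 | (2S)-2,5-dihydroxy-2-[(2Z)-oct-2-en-1-yl]cyclopentan-1-one, C5 epimers | CCCCC/C=C\C[C@@]1(O)CCC(O)C1=O | intermediate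
10 | (3S)-3-hydroxy-3-[(2Z)-oct-2-en-1-yl]-2-oxocyclopentyl acetate, C1 epimers | CCCCC/C=C\C[C@@]1(O)CCC(OC(C)=O)C1=O | intermediate
11 | (triphenylphosphoranylidene)ketene | O=C=C=P(c1ccccc1)(c1ccccc1)c1ccccc1 | starting material
12 | (triphenylphosphoranylidene)acetate ester of 10 at the tertiary oxygen (acyl ylide, not isolated) | CCCCC/C=C\C[C@@]1(OC(=O)C=P(c2ccccc2)(c2ccccc2)c2ccccc2)CCC(OC(C)=O)C1=O | intermediate
13 | (6aS)-6a-[(2Z)-oct-2-en-1-yl]-2-oxo-4,5,6,6a-tetrahydro-2H-cyclopenta[b]furan-4-yl acetate, C4 epimers | CCCCC/C=C\C[C@]12OC(=O)C=C1C(OC(C)=O)CC2 | intermediate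
14 | (6aS)-6a-[(2Z)-oct-2-en-1-yl]-4,5,6,6a-tetrahydro-2H-cyclopenta[b]furan-2,4-diol, epimers at C2 and C4 | CCCCC/C=C\C[C@]12OC(O)C=C1C(O)CC2 | intermediate
15 | (1S,2Z)-2-[(2E)-3-iodoprop-2-en-1-ylidene]-1-[(2Z)-oct-2-en-1-yl]cyclopentane-1,3-diol, C3 epimers | CCCCC/C=C\C[C@@]1(O)CCC(O)/C1=C/C=C/I | intermediate
16 | methyl but-3-enoate | COC(=O)CC=C | starting material
17 | methyl 4-(9-borabicyclo[3.3.1]nonan-9-yl)butanoate (not isolated) | COC(=O)CCCB1C2CCCC1CCC2 | intermediate
18 | methyl (5E,7Z,12S,14Z)-9,12-dihydroxyprosta-5,7,14-trien-1-oate, C9 epimers | CCCCC/C=C\C[C@@]1(O)CCC(O)/C1=C/C=C/CCCC(=O)OC | intermediate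
19 | methyl (5E,7E,12S,14Z)-12-hydroxy-9-oxoprosta-5,7,14-trien-1-oate | CCCCC/C=C\C[C@@]1(O)CCC(=O)/C1=C/C=C/CCCC(=O)OC | intermediate
20 | bis(trimethylsilyl) derivative of 19: 9-silyloxy-9,10-ene and 12-silyl ether (not isolated) | CCCCC/C=C\C[C@@]1(O[Si](C)(C)C)CC=C(O[Si](C)(C)C)/C1=C/C=C/CCCC(=O)OC | intermediate
21 | 12-O-trimethylsilyl ether of 22 (not isolated) | CCCCC/C=C\C[C@@]1(O[Si](C)(C)C)C=CC(=O)/C1=C/C=C/CCCC(=O)OC | intermediate
22 | methyl (5E,7E,12R,14Z)-12-hydroxy-9-oxoprosta-5,7,10,14-tetraen-1-oate | CCCCC/C=C\C[C@@]1(O)C=CC(=O)/C1=C/C=C/CCCC(=O)OC | intermediate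
23 | methyl (5E,7E,12S,14Z)-10,11-epoxy-12-hydroxy-9-oxoprosta-5,7,14-trien-1-oate, epoxide diastereomers | CCCCC/C=C\C[C@@]1(O)C2OC2C(=O)/C1=C/C=C/CCCC(=O)OC | intermediate
24 | methyl (5E,7E,14Z)-10-chloro-11,12-dihydroxy-9-oxoprosta-5,7,14-trien-1-oate, configured at C12 as in 23 (chlorohydrin, not isolated) | CCCCC/C=C\C[C@@]1(O)C(O)C(Cl)C(=O)/C1=C/C=C/CCCC(=O)OC | intermediate
25 | methyl (5E,7E,12R,14Z)-10-chloro-12-hydroxy-9-oxoprosta-5,7,10,14-tetraen-1-oate | CCCCC/C=C\C[C@@]1(O)C=C(Cl)C(=O)/C1=C/C=C/CCCC(=O)OC | intermediate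
26 | methyl (5E,7E,12R,14Z)-12-acetoxy-10-chloro-9-oxoprosta-5,7,10,14-tetraen-1-oate | CCCCC/C=C\C[C@@]1(OC(C)=O)C=C(Cl)C(=O)/C1=C/C=C/CCCC(=O)OC | target

**Count and risks**

Total step count: 16. Longest linear sequence: 16 steps (steps 1–16); compounds 11 and 16 are purchased.

Steps most likely to fail:

Step 5. Discrimination between the enantiotopic ring carbons may be incomplete with an aliphatic acyl group, and enantiopurity may erode through a degenerate shift of the octenyl group. The fallback sets out from 7 and resolves instead of inducing asymmetry. Rearrangement with Al(OTf)3 alone should give the racemic ketol F1. Acylation of its tertiary hydroxyl with (S)-2-methoxy-2-phenylacetyl chloride (DMAP, pyridine) should give two diastereomeric esters, the (1S) ester F2 and the (1R) ester F3, which are separated by chromatography. Methanolysis of F2 (K2CO3, MeOH, 0 °C) returns to the route at 8.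

Step 10. Ring–chain opening of the lactol may be too slow under the chromium conditions, and E selectivity at C5=C6 may be poor. The fallback sets out from 14 and builds the alkenyl iodide through an alkyne. Seyferth–Gilbert homologation with dimethyl (1-diazo-2-oxopropyl)phosphonate (K2CO3, MeOH) should give the enyne diol F4. Hydrozirconation of the terminal alkyne with Cp2Zr(H)Cl (3.5 equiv, two of them consumed by the hydroxyls) is syn and places zirconium on the terminal carbon. Iodinolysis with I2 should then give the E iodide, returning to the route at 15.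

Step 14. The hydroperoxide may attack C7 or C5 of the exocyclic dienone instead of C11 (poor site selectivity), and the acid of step 15 may ionise the tertiary carbinol. The fallback sets out from 19, installs chlorine before the ring double bond and avoids both the epoxide and strong acid. Silylation as in step 13 gives 20. N-chlorosuccinimide chlorinates the enol ether at C10, and mild acidic work-up should give the 10-chloro ketone F5. Its dianion (LiN(SiMe3)2, 2.1 equiv, −78 °C) is selenenylated at C10 with PhSeBr to the chloro selenide F6. Oxidation with H2O2 and pyridine gives the selenoxide F7, whose syn elimination toward C11 returns to the route at 25.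

**Further compounds**

F1 | step 5 | (±)-2-hydroxy-2-[(2Z)-oct-2-en-1-yl]cyclopentan-1-one | CCCCC/C=C\CC1(O)CCCC1=O
F2 | step 5 | (1S)-1-[(2Z)-oct-2-en-1-yl]-2-oxocyclopentyl (2S)-2-methoxy-2-phenylacetate | CCCCC/C=C\C[C@@]1(OC(=O)[C@@H](OC)c2ccccc2)CCCC1=O
F3 | step 5 | (1R)-1-[(2Z)-oct-2-en-1-yl]-2-oxocyclopentyl (2S)-2-methoxy-2-phenylacetate | CCCCC/C=C\C[C@]1(OC(=O)[C@@H](OC)c2ccccc2)CCCC1=O
F4 | step 10 | (1S,2Z)-1-[(2Z)-oct-2-en-1-yl]-2-(prop-2-yn-1-ylidene)cyclopentane-1,3-diol, C3 epimers | CCCCC/C=C\C[C@@]1(O)CCC(O)/C1=C/C#C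
F5 | step 14 | methyl (5E,7E,14Z)-10-chloro-12-hydroxy-9-oxoprosta-5,7,14-trien-1-oate, configured at C12 as in 19, C10 epimers | CCCCC/C=C\C[C@@]1(O)CC(Cl)C(=O)/C1=C/C=C/CCCC(=O)OC
F6 | step 14 | methyl (5E,7E,14Z)-10-chloro-12-hydroxy-9-oxo-10-(phenylselanyl)prosta-5,7,14-trien-1-oate, C10 epimers | CCCCC/C=C\C[C@@]1(O)CC(Cl)([Se]c2ccccc2)C(=O)/C1=C/C=C/CCCC(=O)OC
F7 | step 14 | methyl (5E,7E,14Z)-10-chloro-12-hydroxy-9-oxo-10-(phenylseleninyl)prosta-5,7,14-trien-1-oate | CCCCC/C=C\C[C@@]1(O)CC(Cl)([Se](=O)c2ccccc2)C(=O)/C1=C/C=C/CCCC(=O)OC
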